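**Retrosynthetic overview**

1. Target 26 is reached by BBr3 demethylation of the undeca-O-methyl ether 25. Compound 25 is cut at the C4–O–D1 ether into DE phenol 18 and ABC boronic acid 24 (Chan–Lam coupling).
2. The strategy rests on ring E being a 2-aryloxyphloroglucinol: ether oxygen on E1, hydroxyls on E2, E4 and E6, the oxygen pattern of a folded tri-β-carbonyl chain. Ring E is therefore built, not coupled: E2–E1–E6 come from aryloxymalonate 11, E3–E4–E5 from diethyl acetonedicarboxylate 12, and a double Claisen condensation forms E2–E3 and E5–E6 (14).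
3. The D6–O–E1 ether is made by SN2 on diethyl chloromalonate. Rings B and D both come from 2-bromo-4,6-dimethoxyphenol 5 (Vilsmeier–Haack, then Baeyer–Villiger, from 1-bromo-3,5-dimethoxybenzene 1).
4. For ring D the hydroxyl of 5 is benzylated and the bromide turned into the D6 hydroxyl. For ring B the hydroxyl is arylated with ring A (Chan–Lam) and the bromide replaced by the ring C phenol (Ullmann); boron is then placed on C4 by sterically controlled Ir-catalysed C–H borylation.
5. Ring order: rings A, B, C and D are bought as benzenoid pieces; ring E is the only ring formed (step 6).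

Key step: step 6

Assumption: rings are lettered A to E from the 3,5-dihydroxyphenoxy end; in rings B to E position 1 is the carbon bound to the oxygen that leads back to the preceding ring. The target has no stereocentre.

**Route**

Step 1
Reactants: 1 1-bromo-3,5-dimethoxybenzene
Product: 3 2-bromo-4,6-dimethoxybenzaldehyde, via benzylidene iminium chloride 2 (not isolated)
Conditions: POCl3, DMF, 0 → 90 °C; then H2O
Reagents that add atoms: N,N-dimethylformamide CN(C)C=O; water O
Why: Vilsmeier–Haack formylation of the doubly activated arene should go para to one methoxy group at the position next to bromine, the site between the two methoxy groups being more hindered.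

Step 2
Reactants: 3 2-bromo-4,6-dimethoxybenzaldehyde
Product: 5 2-bromo-4,6-dimethoxyphenol, via aryl formate 4 (not isolated)
Conditions: mCPBA, CH2Cl2, 0 °C → rt; then K2CO3 (cat.), MeOH, rt
Reagents that add atoms: mCPBA OOC(=O)c1cccc(Cl)c1
Why: Baeyer–Villiger (Dakin-type) oxidation, in which the aryl group carrying ortho and para methoxy groups migrates in the Criegee intermediate and the resulting formate is removed by methanolysis.

Step 3
Reactants: 5 2-bromo-4,6-dimethoxyphenol
Product: 6 2-(benzyloxy)-1-bromo-3,5-dimethoxybenzene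
Conditions: BnBr, K2CO3, DMF, 50 °C
Reagents that add atoms: benzyl bromide BrCc1ccccc1
Why: Williamson etherification of an acidic ortho-bromophenol; benzyl is chosen because it should survive ethoxide, hot alkali and methylation and later leave by hydrogenolysis.

Step 4
Reactants: 6 2-(benzyloxy)-1-bromo-3,5-dimethoxybenzene
Product: 9 2-(benzyloxy)-3,5-dimethoxyphenol, via aryllithium 7 (not isolated), via lithium aryltrimethoxyborate 8 (not isolated)
Conditions: n-BuLi, THF, −78 °C; B(OMe)3, −78 °C → rt; then H2O2, aq. NaOH, 0 °C → rt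
Reagents that add atoms: hydrogen peroxide OO
Why: Bromine–lithium exchange, borate trapping and oxidative 1,2-aryl shift from boron to oxygen is the standard conversion of an aryl bromide into a phenol, and the benzyl and methyl ethers are inert to it at low temperature.

Step 5
Reactants: 9 2-(benzyloxy)-3,5-dimethoxyphenol; 10 diethyl chloromalonate
Product: 11 diethyl 2-[2-(benzyloxy)-3,5-dimethoxyphenoxy]malonate
Conditions: K2CO3, acetone, reflux
Reagents that add atoms: none
Why: Williamson-type SN2 O-alkylation of the phenoxide on the doubly activated chloride; the chloride is taken instead of the bromide because it is less prone to halogen transfer to an electron-rich phenoxide.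

Step 6
Reactants: 11 diethyl 2-[2-(benzyloxy)-3,5-dimethoxyphenoxy]malonate; 12 diethyl acetonedicarboxylate
Product: 14 diethyl 5-[2-(benzyloxy)-3,5-dimethoxyphenoxy]-2,4,6-trihydroxybenzene-1,3-dicarboxylate, via acyclic diketo triester 13 (not isolated)
Conditions: NaOEt (1 equiv), EtOH, reflux; then NaOEt (2 equiv), EtOH distilled out against toluene, 110 °C; aq. HCl
Reagents that add atoms: none
Why: Proposed new method: the sodium enolate of 12 should C-acylate on one ester of 11 (crossed Claisen condensation, E2–E3 bond) to give the anion of 13; with more ethoxide the remaining α-methylene carbon then attacks the second malonate ester in a 6-exo-trig Dieckmann-type closure (E5–E6 bond), and threefold enolisation gives the phloroglucinolate of 14. The closest known reaction type is the sodium alkoxide condensation of diethyl malonate with diethyl acetonedicarboxylate to a phloroglucinol dicarboxylate; a 2-aryloxymalonate has not been used in it. The aryloxy group should help, since its inductive pull makes both ester carbonyls more electrophilic, and as a 2-substituent it turns self-acylation of the malonate enolate into a reversible dead end because the quaternary product cannot be deprotonated. The selectivity needed is crossed over self-condensation and C- over O-acylation: the first equivalent of ethoxide converts the more acidic 12 into its enolate and leaves 11 as the only neutral ester electrophile, ethoxide reopens any pyranone formed through oxygen, and removal of ethanol pulls the equilibria to the aromatic polyanion, which cannot revert. No stereocentre is formed, the methine carbon of 11 becoming the sp2 carbon E1.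

Step 7
Reactants: 14 diethyl 5-[2-(benzyloxy)-3,5-dimethoxyphenoxy]-2,4,6-trihydroxybenzene-1,3-dicarboxylate
Product: 16 2-[2-(benzyloxy)-3,5-dimethoxyphenoxy]benzene-1,3,5-triol, via isophthalic diacid 15 (not isolated)
Conditions: aq. NaOH, reflux, argon; then HCl to pH 1, 80 °C
Reagents that add atoms: none
Why: Ester saponification followed by protodecarboxylation, which is easy for phloroglucinol carboxylic acids because ipso protonation of the electron-rich ring gives a β-keto acid tautomer.

Step 8
Reactants: 16 2-[2-(benzyloxy)-3,5-dimethoxyphenoxy]benzene-1,3,5-triol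
Product: 17 2-(benzyloxy)-1,5-dimethoxy-3-(2,4,6-trimethoxyphenoxy)benzene
Conditions: Me2SO4, K2CO3, acetone, reflux, argon
Reagents that add atoms: dimethyl sulfate COS(=O)(=O)OC
Why: Williamson O-methylation with the hard electrophile dimethyl sulfate and K2CO3 in acetone, conditions under which phloroglucinols are methylated on oxygen and not on carbon.

Step 9
Reactants: 17 2-(benzyloxy)-1,5-dimethoxy-3-(2,4,6-trimethoxyphenoxy)benzene
Product: 18 2,4-dimethoxy-6-(2,4,6-trimethoxyphenoxy)phenol
Conditions: H2 (1 atm), Pd/C, EtOAc–MeOH, rt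
Reagents that add atoms: none
Why: Catalytic hydrogenolysis of the benzyl ether should free the D1 hydroxyl while methyl and diaryl ethers stay untouched.

Step 10
Reactants: 5 2-bromo-4,6-dimethoxyphenol; 19 3,5-dimethoxyphenylboronic acid
Product: 20 1-bromo-2-(3,5-dimethoxyphenoxy)-3,5-dimethoxybenzene
Conditions: Cu(OAc)2, pyridine, 4 Å MS, CH2Cl2, air, rt
Reagents that add atoms: none
Why: Chan–Lam oxidative O-arylation at room temperature tolerates phenols with two ortho substituents and leaves the aryl bromide intact, giving the A1–O–B1 ether.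

Step 11
Reactants: 20 1-bromo-2-(3,5-dimethoxyphenoxy)-3,5-dimethoxybenzene; 21 2,6-dimethoxyphenol
Product: 22 2-[2-(3,5-dimethoxyphenoxy)-3,5-dimethoxyphenoxy]-1,3-dimethoxybenzene
Conditions: CuI (cat.), picolinic acid (cat.), K3PO4, DMSO, 110 °C, argon
Reagents that add atoms: none
Why: Ligand-accelerated Ullmann diaryl ether synthesis; the CuI–picolinic acid system is suited to 2,6-disubstituted phenols and ortho-substituted aryl halides, and forms the B6–O–C1 ether.

Step 12
Reactants: 22 2-[2-(3,5-dimethoxyphenoxy)-3,5-dimethoxyphenoxy]-1,3-dimethoxybenzene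
Product: 23 2-{4-[2-(3,5-dimethoxyphenoxy)-3,5-dimethoxyphenoxy]-3,5-dimethoxyphenyl}-4,4,5,5-tetramethyl-1,3,2-dioxaborolane
Conditions: B2pin2, [Ir(OMe)(cod)]2 (cat.), dtbpy (4,4'-di-tert-butyl-2,2'-bipyridine, cat.), THF, 80 °C
Reagents that add atoms: bis(pinacolato)diboron CC1(C)OB(B2OC(C)(C)C(C)(C)O2)OC1(C)C
Why: Sterically controlled iridium-catalysed C–H borylation (Hartwig–Miyaura) should touch only C4–H of ring C, the one aromatic C–H without an ortho substituent, since every C–H of rings A and B lies between two oxygen substituents.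

Step 13
Reactants: 23 2-{4-[2-(3,5-dimethoxyphenoxy)-3,5-dimethoxyphenoxy]-3,5-dimethoxyphenyl}-4,4,5,5-tetramethyl-1,3,2-dioxaborolane
Product: 24 {4-[2-(3,5-dimethoxyphenoxy)-3,5-dimethoxyphenoxy]-3,5-dimethoxyphenyl}boronic acid
Conditions: NaIO4, NH4OAc, acetone–H2O, rt
Reagents that add atoms: water O
Why: Oxidative pinacol ester cleavage: periodate destroys the pinacol released in the hydrolysis equilibrium and so drives it to the free boronic acid, which couples better than the ester in the next step.

Step 14
Reactants: 18 2,4-dimethoxy-6-(2,4,6-trimethoxyphenoxy)phenol; 24 {4-[2-(3,5-dimethoxyphenoxy)-3,5-dimethoxyphenoxy]-3,5-dimethoxyphenyl}boronic acid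
Product: 25 undeca-O-methyl ether of the target (all eleven hydroxyls as OMe)
Conditions: Cu(OAc)2, pyridine, 4 Å MS, CH2Cl2, air, rt
Reagents that add atoms: none
Why: Chan–Lam coupling of a boronic acid without ortho substituents with a di-ortho-substituted phenol, the same pairing as in step 10, should form the C4–O–D1 ether.

Step 15
Reactants: 25 undeca-O-methyl ether of the target
Product: 26 target pentamer CNP0018313.0
Conditions: BBr3 (excess), CH2Cl2, −78 °C → rt, argon; then H2O
Reagents that add atoms: none
Why: Lewis-acid cleavage of aryl methyl ethers by BBr3 (bromide attacks the O-methyl carbon of the boron adduct) should remove all eleven methyl groups without breaking diaryl ether bonds.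

**Compound list**

1 | 1-bromo-3,5-dimethoxybenzene | COc1cc(Br)cc(OC)c1 | starting material
2 | (2-bromo-4,6-dimethoxybenzylidene)dimethyliminium chloride | COc1cc(Br)c(C=[N+](C)C)c(OC)c1.[Cl-] | intermediate
3 | 2-bromo-4,6-dimethoxybenzaldehyde | COc1cc(Br)c(C=O)c(OC)c1 | intermediate
4 | 2-bromo-4,6-dimethoxyphenyl formate | COc1cc(Br)c(OC=O)c(OC)c1 | intermediate
5 | 2-bromo-4,6-dimethoxyphenol | COc1cc(Br)c(O)c(OC)c1 | intermediate
6 | 2-(benzyloxy)-1-bromo-3,5-dimethoxybenzene | COc1cc(Br)c(OCc2ccccc2)c(OC)c1 | intermediate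
7 | [2-(benzyloxy)-3,5-dimethoxyphenyl]lithium | [Li]c1cc(OC)cc(OC)c1OCc1ccccc1 | intermediate
8 | lithium [2-(benzyloxy)-3,5-dimethoxyphenyl]trimethoxyborate | CO[B-](OC)(OC)c1cc(OC)cc(OC)c1OCc1ccccc1.[Li+] | intermediate
9 | 2-(benzyloxy)-3,5-dimethoxyphenol | COc1cc(O)c(OCc2ccccc2)c(OC)c1 | intermediate
10 | diethyl chloromalonate | CCOC(=O)C(Cl)C(=O)OCC | starting material
11 | diethyl 2-[2-(benzyloxy)-3,5-dimethoxyphenoxy]malonate | CCOC(=O)C(Oc1cc(OC)cc(OC)c1OCc1ccccc1)C(=O)OCC | intermediate
12 | diethyl acetonedicarboxylate (diethyl 3-oxopentanedioate) | CCOC(=O)CC(=O)CC(=O)OCC | starting material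
13 | triethyl 1-[2-(benzyloxy)-3,5-dimethoxyphenoxy]-2,4-dioxopentane-1,3,5-tricarboxylate | CCOC(=O)CC(=O)C(C(=O)OCC)C(=O)C(Oc1cc(OC)cc(OC)c1OCc1ccccc1)C(=O)OCC | intermediate
14 | diethyl 5-[2-(benzyloxy)-3,5-dimethoxyphenoxy]-2,4,6-trihydroxybenzene-1,3-dicarboxylate | CCOC(=O)c1c(O)c(C(=O)OCC)c(O)c(Oc2cc(OC)cc(OC)c2OCc2ccccc2)c1O | intermediate
15 | 5-[2-(benzyloxy)-3,5-dimethoxyphenoxy]-2,4,6-trihydroxybenzene-1,3-dicarboxylic acid | OC(=O)c1c(O)c(C(=O)O)c(O)c(Oc2cc(OC)cc(OC)c2OCc2ccccc2)c1O | intermediate
16 | 2-[2-(benzyloxy)-3,5-dimethoxyphenoxy]benzene-1,3,5-triol | Oc1cc(O)c(Oc2cc(OC)cc(OC)c2OCc2ccccc2)c(O)c1 | intermediate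
17 | 2-(benzyloxy)-1,5-dimethoxy-3-(2,4,6-trimethoxyphenoxy)benzene | COc1cc(OC)c(Oc2cc(OC)cc(OC)c2OCc2ccccc2)c(OC)c1 | intermediate
18 | 2,4-dimethoxy-6-(2,4,6-trimethoxyphenoxy)phenol | COc1cc(OC)c(Oc2cc(OC)cc(OC)c2O)c(OC)c1 | intermediate
19 | 3,5-dimethoxyphenylboronic acid | COc1cc(OC)cc(B(O)O)c1 | starting material
20 | 1-bromo-2-(3,5-dimethoxyphenoxy)-3,5-dimethoxybenzene | COc1cc(OC)cc(Oc2c(Br)cc(OC)cc2OC)c1 | intermediate
21 | 2,6-dimethoxyphenol | COc1cccc(OC)c1O | starting material
22 | 2-[2-(3,5-dimethoxyphenoxy)-3,5-dimethoxyphenoxy]-1,3-dimethoxybenzene | COc1cc(OC)cc(Oc2c(OC)cc(OC)cc2Oc2c(OC)cccc2OC)c1 | intermediate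
23 | 2-{4-[2-(3,5-dimethoxyphenoxy)-3,5-dimethoxyphenoxy]-3,5-dimethoxyphenyl}-4,4,5,5-tetramethyl-1,3,2-dioxaborolane | COc1cc(OC)cc(Oc2c(OC)cc(OC)cc2Oc2c(OC)cc(B3OC(C)(C)C(C)(C)O3)cc2OC)c1 | intermediate
24 | {4-[2-(3,5-dimethoxyphenoxy)-3,5-dimethoxyphenoxy]-3,5-dimethoxyphenyl}boronic acid | COc1cc(OC)cc(Oc2c(OC)cc(OC)cc2Oc2c(OC)cc(B(O)O)cc2OC)c1 | intermediate
25 | undeca-O-methyl ether of the target | COc1cc(OC)cc(Oc2c(OC)cc(OC)cc2Oc2c(OC)cc(Oc3c(OC)cc(OC)cc3Oc3c(OC)cc(OC)cc3OC)cc2OC)c1 | intermediate
26 | CNP0018313.0 | Oc1cc(O)cc(Oc2c(O)cc(O)cc2Oc2c(O)cc(Oc3c(O)cc(O)cc3Oc3c(O)cc(O)cc3O)cc2O)c1 | target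

**Step count**

Total steps: 15. Longest linear sequence: 11 (steps 1 to 9, 14, 15).

**Steps most likely to fail**

Step 6. The ring-closing acylation may stall at the open-chain stage or be diverted through oxygen, and ethoxide may cleave the malonate by retro-Claisen loss of diethyl carbonate before the ring closes. The fallback uses known chemistry and buys ring E instead of building it. It sets out from bromide 6, which is coupled with purchased 2,4,6-trimethoxyphenol F1 in an Ullmann diaryl ether synthesis (CuI, picolinic acid, K3PO4, DMSO, 110 °C, argon). This gives the D6–O–E1 ether directly and comes back to the route at 17, so steps 4 to 8 are bypassed.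

Step 11. Both partners carry ortho substituents at the reacting centres, so C–O bond formation may be slow enough for protodebromination of 20 and degradation of the phenol to take over. The fallback reverses the order of bond formation and lets a formyl group activate the bromide. It sets out from aldehyde 3, whose bromide ortho to the formyl group is displaced by 21 (CuI cat., K2CO3, DMF, 120 °C) to give 2-(2,6-dimethoxyphenoxy)-4,6-dimethoxybenzaldehyde F2. Baeyer–Villiger oxidation (mCPBA, CH2Cl2) gives 2-(2,6-dimethoxyphenoxy)-4,6-dimethoxyphenyl formate F3, and methanolysis (K2CO3, MeOH) gives 2-(2,6-dimethoxyphenoxy)-4,6-dimethoxyphenol F4. Chan–Lam coupling of F4 with 19 (Cu(OAc)2, pyridine, CH2Cl2, air) comes back to the route at 22.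

Step 14. Oxidation of the very electron-rich phenol 18 by divalent copper under air and protodeboronation of 24 may outrun the C–O coupling. The fallback avoids oxidative conditions and forms the chain linearly by two Ullmann couplings under argon. It sets out from 18 and purchased 4-bromo-2,6-dimethoxyphenol F5. F5 is benzylated (BnBr, K2CO3, DMF) to 2-(benzyloxy)-5-bromo-1,3-dimethoxybenzene F6. Coupling of 18 with F6 (CuI, picolinic acid, K3PO4, DMSO, 100 °C) gives 2-(benzyloxy)-5-[2,4-dimethoxy-6-(2,4,6-trimethoxyphenoxy)phenoxy]-1,3-dimethoxybenzene F7. Hydrogenolysis (H2, Pd/C) gives 4-[2,4-dimethoxy-6-(2,4,6-trimethoxyphenoxy)phenoxy]-2,6-dimethoxyphenol F8. A second Ullmann coupling of F8 with bromide 20 comes back to the route at 25, so steps 11 to 13 are not needed.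

**Further compounds**

F1 | step 6 | 2,4,6-trimethoxyphenol | COc1cc(OC)c(O)c(OC)c1
F2 | step 11 | 2-(2,6-dimethoxyphenoxy)-4,6-dimethoxybenzaldehyde | COc1cc(OC)c(C=O)c(Oc2c(OC)cccc2OC)c1
F3 | step 11 | 2-(2,6-dimethoxyphenoxy)-4,6-dimethoxyphenyl formate | COc1cc(OC)c(OC=O)c(Oc2c(OC)cccc2OC)c1
F4 | step 11 | 2-(2,6-dimethoxyphenoxy)-4,6-dimethoxyphenol | COc1cc(OC)c(O)c(Oc2c(OC)cccc2OC)c1
F5 | step 14 | 4-bromo-2,6-dimethoxyphenol | COc1cc(Br)cc(OC)c1O
F6 | step 14 | 2-(benzyloxy)-5-bromo-1,3-dimethoxybenzene | COc1cc(Br)cc(OC)c1OCc1ccccc1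
F7 | step 14 | 2-(benzyloxy)-5-[2,4-dimethoxy-6-(2,4,6-trimethoxyphenoxy)phenoxy]-1,3-dimethoxybenzene | COc1cc(Oc2c(OC)cc(OC)cc2Oc2c(OC)cc(OC)cc2OC)cc(OC)c1OCc1ccccc1
F8 | step 14 | 4-[2,4-dimethoxy-6-(2,4,6-trimethoxyphenoxy)phenoxy]-2,6-dimethoxyphenol | COc1cc(Oc2c(OC)cc(OC)cc2Oc2c(OC)cc(OC)cc2OC)cc(OC)c1O
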